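## Retrosynthetic overview

1. The Z-2-methylbut-2-enoate (angelate) is put on last, by esterifying only the primary C4 hydroxymethyl of a bicyclic triol with angelic acid.
2. The triol comes from an open-chain (10R,11R)-epoxy alcohol in one cascade: ring A closes first (C4–C5 bond), then ring B (C9–C10 bond), and water ends the cascade at C8.
3. The epoxy alcohol comes from the terminal E-enal by an amine/phosphoric acid-catalysed asymmetric epoxidation, which sets the first two stereocentres; all later centres are relayed from them.
4. The enal comes from umbelliprenin by allylic oxidation of the terminal E-methyl; umbelliprenin comes from umbelliferone and (2E,6E)-farnesyl bromide.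

## Conventions and assumptions

- Numbering: open-chain compounds use farnesyl numbering (C1 = OCH2, C12 = the oxidised E-methyl carbon on C11). Bicyclic compounds use drimane numbering (C3 carbinol, C4 quaternary, C5/C10 ring fusion, C8 tertiary carbinol, C9 bearing the CH2OAr carbon C11, C12 the methyl on C8). ArO = (2-oxo-2H-chromen-7-yl)oxy.
- Target reading: the SMILES is read as the Z ester (angelate) on a trans-decalin with 3R,4S,5S,8S,9R,10R configuration. The 3-OH, 4-CH2O-acyl, 8-OH and 9-CH2OAr groups are equatorial; the three methyls are axial on one face.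
- Assumption: the facial sense of the catalyst pair in step 3 is taken by analogy with simple α-methyl-β-alkyl enals. If it gives the mirror-image epoxide, the quinine-derived amine and the (R)-acid are used instead.

## Route

Step 1
Reactants: 1 umbelliferone (7-hydroxy-2H-chromen-2-one); 2 (2E,6E)-farnesyl bromide
Product: 3 umbelliprenin, 7-{[(2E,6E)-3,7,11-trimethyldodeca-2,6,10-trien-1-yl]oxy}-2H-chromen-2-one
Conditions: K2CO3, acetone, 56 °C
Reagents that add atoms: none
Why: Williamson ether synthesis, an SN2 O-alkylation of the acidic 7-hydroxyl by a primary allylic bromide that leaves both E alkenes untouched.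

Step 2
Reactants: 3 umbelliprenin
Product: 5 (2E,6E,10E)-2,6,10-trimethyl-12-[(2-oxo-2H-chromen-7-yl)oxy]dodeca-2,6,10-trienal, via allylic alcohol 4 (not isolated)
Conditions: SeO2 (0.3 equiv), tBuOOH, salicylic acid (cat.), CH2Cl2, 0 °C to rt; SiO2 plug; then MnO2, CH2Cl2, rt
Reagents that add atoms: selenium dioxide, O=[Se]=O (transfers the oxygen); tert-butyl hydroperoxide, CC(C)(C)OO (reoxidant and ultimate oxygen source)
Why: Riley allylic oxidation (ene reaction then [2,3]-sigmatropic shift) takes the E-methyl of the terminal, least hindered trisubstituted alkene, the 2,3-alkene being deactivated by its allylic aryloxy group, and MnO2 then oxidises only the allylic alcohol so that alcohol and aldehyde converge on the E-enal.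

Step 3
Reactants: 5 (2E,6E,10E)-2,6,10-trimethyl-12-[(2-oxo-2H-chromen-7-yl)oxy]dodeca-2,6,10-trienal
Product: 7 (10R,11R)-10,11-epoxy-12-hydroxy-10,11-dihydroumbelliprenin (trans-oxirane; CH2OH and CH3 on C11; CH2OH trans to the C9 chain), via epoxy aldehyde 6 (not isolated)
Conditions: 9-amino-9-deoxy-epi-quinidine (10 mol %), (S)-3,3'-bis(2,4,6-triisopropylphenyl)-1,1'-binaphthyl-2,2'-diyl hydrogen phosphate (20 mol %), 50% aq. H2O2, THF, 50 °C; then MeOH, NaBH4, 0 °C
Reagents that add atoms: hydrogen peroxide, OO
Why: Iminium-catalysed Weitz–Scheffer-type epoxidation of an α-branched enal by a chiral primary amine/chiral phosphate ion pair activates only the C10=C11 bond, hydroperoxide adds to one face and the enamine closes the oxirane with the E relationship kept, which sets C10 (R) and C11 as the first stereocentres (2S,3R aldehyde, becoming 10R,11R on reduction only through a priority change), and NaBH4 in the cold reduces the aldehyde alone.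

Step 4
Reactants: 7 (10R,11R)-10,11-epoxy-12-hydroxy-10,11-dihydroumbelliprenin; 8 3,5-bis(trifluoromethyl)phenylboronic acid
Product: 11 7-{[(3R,4S,5S,8S,9R,10R)-3,8-dihydroxy-4-(hydroxymethyl)-4,8,10-trimethyl-trans-decalin-9-yl]methoxy}-2H-chromen-2-one, via boronic monoester 9 (not isolated), via cyclic boronate 10 (not isolated)
Conditions: 8 (1.1 equiv), H2O (1 equiv), (CF3)2CHOH/CH2Cl2 4:1, −20 to 0 °C; then HN(CH2CH2OH)2, Et2O, rt
Reagents that add atoms: water, O
Why: Proposed new method: a boronic-acid-templated, water-terminated epoxy-polyene bicyclisation, in which 8 condenses with the only hydroxyl of 7 to give monoester 9, whose boron (made more Lewis acidic by hydrogen bonding of its B–OH to the fluorinated alcohol) chelates the oxirane oxygen in a five-membered ring so that the C11–O bond ionises at the tertiary carbon, while the chelate holds both C12–H bonds out of the antiperiplanar alignment needed for a semipinacol hydride shift and no acyl group is present to take part; the 6,7-alkene attacks C11 anti to the leaving oxygen through a chair and the 2,3-alkene attacks the resulting cation through a second chair (ring A, then ring B), which relays the 10R,11R epoxide and the two E alkenes into 3R, 4S (equatorial CH2O from the E position, axial CH3), 5S, 10R and 9R (equatorial CH2OAr); the tertiary C8 cation, in a medium that is neither basic nor nucleophilic, is captured by water on the equatorial face, anti to the new C9–C10 bond and away from the axial C10 methyl (8S), and the proton set free removes hydroxide from the borate to leave the neutral six-membered boronate 10, which takes the acid out of the medium and is cleaved by diethanolamine; the closest known reactions are Lewis-acid or fluorinated-alcohol-promoted epoxide-initiated cation–olefin polycyclisation (including the BF3-promoted bicyclisation of epoxy-umbelliprenin), the hydroxyl-terminated superacid cyclisation of farnesyl acetate, and boronic or borinic acid activation of 2,3-epoxy alcohols.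

Step 5
Reactants: 11 7-{[(3R,4S,5S,8S,9R,10R)-3,8-dihydroxy-4-(hydroxymethyl)-4,8,10-trimethyl-trans-decalin-9-yl]methoxy}-2H-chromen-2-one; 12 angelic acid, (Z)-2-methylbut-2-enoic acid
Product: 13 {(3R,4S,5S,8S,9R,10R)-3,8-dihydroxy-4,8,10-trimethyl-9-{[(2-oxo-2H-chromen-7-yl)oxy]methyl}-trans-decalin-4-yl}methyl (Z)-2-methylbut-2-enoate (CNP0139045.1)
Conditions: 12, 2,4,6-Cl3C6H2COCl, Et3N, toluene, rt; then 11, toluene, 60 °C
Reagents that add atoms: none
Why: Yamaguchi esterification through the mixed anhydride, run without DMAP so that the Z enoate does not isomerise to the E (tiglate) ester, acylates the primary hydroxyl in preference to the secondary C3 hydroxyl next to quaternary C4 and the tertiary C8 hydroxyl, and touches no stereocentre.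

## Compound list

1 | umbelliferone (7-hydroxy-2H-chromen-2-one) | Oc1ccc2ccc(=O)oc2c1 | starting material
2 | (2E,6E)-farnesyl bromide | CC(C)=CCC/C(C)=C/CC/C(C)=C/CBr | starting material
3 | umbelliprenin | CC(C)=CCC/C(C)=C/CC/C(C)=C/COc1ccc2ccc(=O)oc2c1 | intermediate
4 | (2E,6E,10E)-12-hydroxyumbelliprenin (allylic alcohol) | OC/C(C)=C/CC/C(C)=C/CC/C(C)=C/COc1ccc2ccc(=O)oc2c1 | intermediate
5 | (2E,6E,10E)-2,6,10-trimethyl-12-[(2-oxo-2H-chromen-7-yl)oxy]dodeca-2,6,10-trienal | O=C/C(C)=C/CC/C(C)=C/CC/C(C)=C/COc1ccc2ccc(=O)oc2c1 | intermediate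
6 | (2S,3R)-3-{(3E,7E)-3,7-dimethyl-9-[(2-oxo-2H-chromen-7-yl)oxy]nona-3,7-dien-1-yl}-2-methyloxirane-2-carbaldehyde | O=C[C@@]1(C)O[C@@H]1CC/C(C)=C/CC/C(C)=C/COc1ccc2ccc(=O)oc2c1 | intermediate
7 | (10R,11R)-10,11-epoxy-12-hydroxy-10,11-dihydroumbelliprenin | OC[C@@]1(C)O[C@@H]1CC/C(C)=C/CC/C(C)=C/COc1ccc2ccc(=O)oc2c1 | intermediate
8 | 3,5-bis(trifluoromethyl)phenylboronic acid | OB(O)c1cc(C(F)(F)F)cc(C(F)(F)F)c1 | starting material
9 | O12-[aryl(hydroxy)boryl] monoester of 7 (aryl = 3,5-bis(trifluoromethyl)phenyl) | OB(OC[C@@]1(C)O[C@@H]1CC/C(C)=C/CC/C(C)=C/COc1ccc2ccc(=O)oc2c1)c1cc(C(F)(F)F)cc(C(F)(F)F)c1 | intermediate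
10 | cyclic arylboronate of 11 (1,3,2-dioxaborinane across the C3 oxygen and the C4 CH2O oxygen; 8-OH free) | FC(F)(F)c1cc(B2OC[C@]3(C)[C@H]4CC[C@](C)(O)[C@@H](COc5ccc6ccc(=O)oc6c5)[C@]4(C)CC[C@H]3O2)cc(C(F)(F)F)c1 | intermediate
11 | 7-{[(3R,4S,5S,8S,9R,10R)-3,8-dihydroxy-4-(hydroxymethyl)-4,8,10-trimethyl-trans-decalin-9-yl]methoxy}-2H-chromen-2-one | OC[C@]1(C)[C@H]2CC[C@](C)(O)[C@@H](COc3ccc4ccc(=O)oc4c3)[C@]2(C)CC[C@H]1O | intermediate
12 | angelic acid, (Z)-2-methylbut-2-enoic acid | C/C=C(/C)C(=O)O | starting material
13 | CNP0139045.1, the C4-CH2O angelate of 11 | C/C=C(/C)C(=O)OC[C@]1(C)[C@H]2CC[C@](C)(O)[C@@H](COc3ccc4ccc(=O)oc4c3)[C@]2(C)CC[C@H]1O | target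

## Step count and risks

Total steps: 5. Longest linear sequence: 5 steps (1 → 3 → 5 → 7 → 11 → 13).

**Step 4 (the proposed new reaction).** The likely failures are proton loss from the C8 cation to alkenes instead of water capture, arrest after ring A, and ionisation of the allylic aryl ether. The fallback uses known chemistry, sets out from 7 and comes back at 11. Silylation of 7 (TBSCl, imidazole, DMF) gives the silyl ether F1. BF3·OEt2 in CH2Cl2 at −78 °C effects the known proton-loss-terminated epoxy-polyene bicyclisation to the exocyclic 8(12)-alkene F2 together with the endocyclic 7-ene F3. Both alkenes give the same tertiary C8 radical on Mukaiyama hydration (Co(acac)2, PhSiH3, O2, iPrOH), and oxygen is taken up on the equatorial face, away from the axial C10 methyl, to give the tertiary alcohol F4. Bu4NF in THF removes the silyl group and returns the route at 11.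

**Step 5.** The likely failures are partial Z to E isomerisation of the acyl group and competing acylation of the C3 hydroxyl. The fallback sets out from 11 and comes back at 13. Steglich acylation of the primary hydroxyl with 2-[bis(2,2,2-trifluoroethoxy)phosphoryl]propanoic acid (DCC, cat. DMAP, CH2Cl2, −20 °C) uses an acid that cannot isomerise, so DMAP and low temperature can be used for selectivity; it gives the phosphonate ester F5. Still–Gennari olefination with acetaldehyde (KN(SiMe3)2, 18-crown-6, THF, −78 °C) then builds the Z-2-methylbut-2-enoate in place and gives 13.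

**Step 3.** The likely failures are insufficient enantioselectivity or conversion on this long-chain α,β-disubstituted enal. The fallback sets out from 4 (isolated by stopping step 2 before the MnO2 treatment) and comes back at 7. Sharpless–Katsuki epoxidation (Ti(OiPr)4, D-(−)-diethyl tartrate, tBuOOH, 4 Å sieves, CH2Cl2, −20 °C) gives the (10R,11R) epoxy alcohol directly, the hydroxyl directing the oxidant to the 10,11-alkene; no new compound is made (F0).

## Further compounds

F1 | step 4 | tert-butyldimethylsilyl ether of 7 at O12 | CC(C)(C)[Si](C)(C)OC[C@@]1(C)O[C@@H]1CC/C(C)=C/CC/C(C)=C/COc1ccc2ccc(=O)oc2c1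
F2 | step 4 | exocyclic 8(12)-alkene: 3-hydroxy, C4 CH2OTBS, 9-CH2OAr trans-decalin with the configuration of 11 at C3, C4, C5, C9 and C10 | CC(C)(C)[Si](C)(C)OC[C@]1(C)[C@H]2CCC(=C)[C@@H](COc3ccc4ccc(=O)oc4c3)[C@]2(C)CC[C@H]1O
F3 | step 4 | endocyclic 7-ene isomer of F2 | CC(C)(C)[Si](C)(C)OC[C@]1(C)[C@H]2CC=C(C)[C@@H](COc3ccc4ccc(=O)oc4c3)[C@]2(C)CC[C@H]1O
F4 | step 4 | tert-butyldimethylsilyl ether of 11 at the C4 CH2O oxygen | CC(C)(C)[Si](C)(C)OC[C@]1(C)[C@H]2CC[C@](C)(O)[C@@H](COc3ccc4ccc(=O)oc4c3)[C@]2(C)CC[C@H]1O
F5 | step 5 | 2-[bis(2,2,2-trifluoroethoxy)phosphoryl]propanoate of 11 at the C4 CH2O oxygen (mixture at the phosphonate α-carbon) | CC(C(=O)OC[C@]1(C)[C@H]2CC[C@](C)(O)[C@@H](COc3ccc4ccc(=O)oc4c3)[C@]2(C)CC[C@H]1O)P(=O)(OCC(F)(F)F)OCC(F)(F)F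
F0 | step 3 | none | none
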